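## Analysis of the target

The target is a 2,3-dihydro-1-benzofuran (O1, C2, C3, C3a, C4–C7, C7a). Ring A carries a phenol at C4 and an (E)-4-hydroxystyryl group at C6; C2 bears a 2,4-dihydroxyphenyl ring and C3 a 3,5-dihydroxyphenyl ring. Both stereocentres are S, which places the two aryl groups trans, the more stable arrangement on this ring. The sensitive parts are six free phenols, an electron-rich stilbene, a doubly benzylic C3–H and the C2–O1 bond, a benzylic aryl ether whose benzylic carbon sits on an ortho,para-dioxygenated ring and can ionise under acid. The hard part is absolute configuration: C2 and C3 carry only aryl groups, hydrogen and ring bonds, so the finished molecule offers no carbonyl or heteroatom handle for an asymmetric reaction. A second problem is ring A, which has two different oxygen functions flanking C3a. Because trans is favoured, one stereocentre made as a single enantiomer can govern the other. The route rests on the fact that O1–C2–C3–C3a–C7a, with the aryl group on C2, is the pyranone ring of a (2S)-flavanone with its carbonyl carbon taken out (C3a is the flavanone C4a). Flavanones can be made with defined C2 from chromones, and a Wolff ring contraction pushes the carbonyl carbon out of the ring as a carboxyl group on C3, where a handle for the second aryl group is needed.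

## Retrosynthetic reasoning

**20 from 19.** The six O–CH3 bonds are cut last. Methyl ethers are the one phenol protection that passes organolithium, Lewis-acid, photochemical and radical steps unchanged. The forward reaction is a global ether cleavage that must leave C2–O1 and the alkene intact.

**19 from 17 and 18.** The stilbene C=C is cut. This keeps the light- and acid-sensitive alkene out of all earlier steps and reduces the C6 substituent to a formyl group. The forward reaction must be E-selective, which a benzylic phosphonate olefination is.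

**17 from 16 from 15.** These are adjustments of the C6 carbon: aldehyde from primary alcohol, alcohol from its silyl ether. The silyloxymethyl group is the inert form in which this carbon travels from the first step.

**15 from 13 and 14.** The C3–aryl bond is cut, with a carboxyl group on C3 as a radical precursor. The cut is made here because C3 has no other activating group and a C3 carboxylic acid is what a ring contraction delivers. Both C3 epimers of 13 give the same planar radical, and the C2 aryl group has to direct the new bond trans.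

**13 from 11 (through 12).** This is the central disconnection. The C3–C3a bond is cut and the carboxyl carbon is put back between C3 and C3a, giving a chroman-4-one with a diazo group on C3. Forward, the ring A carbon migrates from the carbonyl carbon to C3, the ring contracts from six to five members and the former carbonyl carbon becomes the acid. C2 is not involved.

**11 from 9 (through 10).** The diazo group replaces the two C3 hydrogens of the flavanone. The forward reaction has to do this without opening the pyranone ring, which would racemise C2.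

**9 from 7 and 8.** The C2–aryl bond is cut to a chromone and an arylboronic acid. This is the only step in which a chiral catalyst sets a stereocentre, and it does so on a flat, simple substrate.

**7 from 5 (through 6).** C2 of the chromone is removed as a one-carbon unit, breaking O1–C2 and C2–C3. Forward, this is the condensation of an ortho-hydroxy acetophenone with a formamide acetal followed by ring closure.

**5 from 4, 4 from 2 (through 3), 2 from 1.** The acetyl group is placed between the two methoxy groups of ring A by directed lithiation. One methyl ether next to the ketone is removed under chelation control, which differentiates the two ring A oxygens. The benzylic alcohol is silylated first.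

## Alternatives that were turned down

**Alternative 1:** Here ring A itself is disconnected (C3a–C7a, C4–C5 and C4–O), back to the open-chain furan-yne A1, methyl 5-{[(1S,2R)-1-(2,4-dimethoxyphenyl)-2-(3,5-dimethoxyphenyl)but-3-yn-1-yl]oxy}furan-3-carboxylate. Forward, Ph3PAuNTf2 (monovalent gold) or AuCl3 (trivalent gold) activates the alkyne, the furan adds, and the cascade through an arene oxide gives the phenol A2, methyl (2S,3S)-2-(2,4-dimethoxyphenyl)-3-(3,5-dimethoxyphenyl)-4-hydroxy-2,3-dihydrobenzofuran-6-carboxylate, with ring A and the dihydrofuran ring closed together.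
- In its favour: the C4 hydroxyl appears free and already distinguished from O1, and the ring A pattern is fixed by the cascade. On this point it is stronger than the chosen route, which needs a chelation-controlled demethylation.
- Against it: A1 is a 2-alkoxyfuran, an acid-labile ketene-acetal-like ether, whose O–C bond goes to a 2,4-dimethoxybenzylic carbon. Both stereocentres would have to be set on an open chain that has a doubly activated propargylic C–H, with no obvious catalytic method. A tether joined to the furan through oxygen is outside the usual scope of this phenol synthesis.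
- Comparison: the ester of A2 needs the same redox and olefination end-game, so nothing is saved. The chosen route sets C2 on a chromone by catalysis and C3 by substrate control.

**Alternative 2:** The C2–C3 bond is cut. Forward, the diaryl diazomethane A3, 5-bromo-1-[(2,4-dimethoxyphenyl)methoxy]-2-[diazo(3,5-dimethoxyphenyl)methyl]-3-methoxybenzene, gives with Rh2(PTAD)4 (divalent rhodium; used as whichever enantiomer delivers A4) a donor/donor carbene at C3. The carbene inserts into the benzylic ether C–H bond and closes the five-membered ring to A4, (2R,3S)-cis-6-bromo-2-(2,4-dimethoxyphenyl)-3-(3,5-dimethoxyphenyl)-4-methoxy-2,3-dihydrobenzofuran.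
- In its favour: both stereocentres come from one catalytic step, the route is convergent, and the C6 bromide allows the styryl group to be attached directly. It is clearly stronger in step economy.
- Against it: the insertion gives the cis isomer, so C2 must afterwards be epimerised by ionising C2–O1 on a sensitive compound. The carbene-bearing ring is substituted at both ortho positions, which makes A3 hard to prepare and twists the carbene. The C–H bond is activated by a 2,4-dimethoxyphenyl group, which favours a stepwise hydride-transfer course with loss of stereocontrol.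
- Comparison: the chosen route is longer, but the trans relation arises directly and the two control elements (catalyst for C2, C2 for C3) are independent of each other.

**Alternative 3:** The C7a–O1 and C3–C3a bonds are cut. Forward, CsF releases the C3a≡C7a aryne from the silyl triflate A5, methyl 3-methoxy-4-(trifluoromethylsulfonyloxy)-5-(trimethylsilyl)benzoate. The oxygen of the epoxide A6, (2R,3R)-2-[2,4-bis(trifluoromethylsulfonyloxy)phenyl]-3-(3,5-dimethoxyphenyl)oxirane, adds to C7a, and the C3a anion takes the C3 epoxide carbon. The product is A7, methyl (2S,3S)-2-[2,4-bis(trifluoromethylsulfonyloxy)phenyl]-3-(3,5-dimethoxyphenyl)-4-methoxy-2,3-dihydrobenzofuran-6-carboxylate.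
- In its favour: it is the most convergent of all, the methoxy group steers the regiochemistry of aryne attack, and enantiopure epoxides of this kind are accessible.
- Against it: the aryl anion cannot displace the oxonium oxygen from the back, so the C3–O bond must break first. C3 therefore passes through a cation-like state and its configuration is not transferred reliably. The two triflates, needed to stop ionisation at C2, must survive fluoride and later be converted to phenols. Aryne insertions into epoxides are established only for simple cases.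
- Comparison: it is stronger in convergence. The chosen route offers a C3 stereocentre that is set last, on the ring, under control of C2.

Key step: step 7

## Route

Assumption: (R)-t-BuPyOX is taken to give the (2S)-flavanone, by analogy with the (S)-ligand giving (R)-configured β-aryl ketones; if the sense is the opposite, the antipodal ligand is used.

Step 1
Reactants: 1 3,5-dimethoxybenzyl alcohol
Product: 2 [(3,5-dimethoxyphenyl)methoxy]tri(propan-2-yl)silane
Conditions: i-Pr3SiCl, imidazole, DMF, rt
Reagents that add atoms: triisopropylsilyl chloride, CC(C)[Si](Cl)(C(C)C)C(C)C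
Why: Standard silylation of a primary alcohol. The triisopropylsilyl ether is chosen because it has to pass n-BuLi, BCl3 and an acid-mediated ring closure before fluoride removes it.

Step 2
Reactants: 2 [(3,5-dimethoxyphenyl)methoxy]tri(propan-2-yl)silane
Product: 4 1-[2,6-dimethoxy-4-(triisopropylsilyloxymethyl)phenyl]ethan-1-one, via aryllithium 3 (not isolated)
Conditions: n-BuLi, THF, 0 °C to rt; then MeC(O)N(OMe)Me, −78 to 0 °C; aq. NH4Cl
Reagents that add atoms: N-methoxy-N-methylacetamide, CC(=O)N(C)OC; n-butyllithium, [Li]CCCC (lithium of 3 only)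
Why: Directed ortho-metalation: the position between the two methoxy groups is the most acidic, so 3 forms regioselectively. N-Methoxy-N-methyl amides stop cleanly at the ketone stage with aryllithiums.

Step 3
Reactants: 4 1-[2,6-dimethoxy-4-(triisopropylsilyloxymethyl)phenyl]ethan-1-one
Product: 5 1-[2-hydroxy-6-methoxy-4-(triisopropylsilyloxymethyl)phenyl]ethan-1-one
Conditions: BCl3 (1.1 equiv), CH2Cl2, −78 to 0 °C; H2O
Reagents that add atoms: none
Why: Chelation-controlled demethylation: BCl3 bound between the carbonyl oxygen and one ortho methoxy group delivers chloride to that methyl group only. The boron chelate of the product is a weak Lewis acid, so the second ortho ether and the silyl ether should remain.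

Step 4
Reactants: 5 1-[2-hydroxy-6-methoxy-4-(triisopropylsilyloxymethyl)phenyl]ethan-1-one
Product: 7 5-methoxy-7-(triisopropylsilyloxymethyl)-4H-chromen-4-one, via enaminone 6 (not isolated)
Conditions: Me2NCH(OMe)2, toluene, 100 °C; evaporate; then TsOH·H2O, CH2Cl2, rt
Reagents that add atoms: N,N-dimethylformamide dimethyl acetal, COC(OC)N(C)C
Why: The enaminone route to chromones: condensation of the methyl ketone with the amide acetal gives the vinylogous amide 6. Under acid the phenol adds to its β-carbon and dimethylamine is expelled, which closes the pyranone ring.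

Step 5
Reactants: 7 5-methoxy-7-(triisopropylsilyloxymethyl)-4H-chromen-4-one; 8 (2,4-dimethoxyphenyl)boronic acid
Product: 9 (2S)-2-(2,4-dimethoxyphenyl)-5-methoxy-7-(triisopropylsilyloxymethyl)chroman-4-one
Conditions: Pd(OCOCF3)2 (5–10 mol %), (R)-t-BuPyOX, NH4PF6, H2O, ClCH2CH2Cl, 60 °C
Reagents that add atoms: none
Why: Asymmetric conjugate addition of an arylboronic acid to a chromone under cationic divalent palladium with a pyridine-oxazoline ligand: transmetalation, insertion of C2=C3 into the Pd–aryl bond and protonolysis of the palladium enolate by water. The tert-butyl group of the ligand distinguishes the two faces of the chromone and so sets C2 as S.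

Step 6
Reactants: 9 (2S)-2-(2,4-dimethoxyphenyl)-5-methoxy-7-(triisopropylsilyloxymethyl)chroman-4-one
Product: 11 (2R)-3-diazo-2-(2,4-dimethoxyphenyl)-5-methoxy-7-(triisopropylsilyloxymethyl)chroman-4-one, via trifluoroacetyl ketone 10 (not isolated)
Conditions: LiN(SiMe3)2, THF, −78 °C; CF3CO2CH2CF3, −78 °C; aq. NH4Cl; then 4-AcNHC6H4SO2N3, Et3N, H2O, MeCN, 0 °C
Reagents that add atoms: 4-acetamidobenzenesulfonyl azide, CC(=O)Nc1ccc(cc1)S(=O)(=O)N=[N+]=[N-]; 2,2,2-trifluoroethyl trifluoroacetate, FC(F)(F)COC(=O)C(F)(F)F (trifluoroacetyl group of 10 only)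
Why: Detrifluoroacetylative diazo transfer: C3 is deprotonated and trifluoroacetylated at −78 °C, and the activated diketone 10 takes the diazo group from the sulfonyl azide under a weak amine base, losing the trifluoroacetyl group. Brief deprotonation at −78 °C and a weak base at 0 °C are meant to prevent β-elimination of the ring A phenoxide, and once C3 is the diazo carbon this pathway is closed. C2 is unchanged in space; its descriptor becomes R only because C3 now outranks the aryl group.

Step 7
Reactants: 11 (2R)-3-diazo-2-(2,4-dimethoxyphenyl)-5-methoxy-7-(triisopropylsilyloxymethyl)chroman-4-one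
Product: 13 (2S)-2-(2,4-dimethoxyphenyl)-4-methoxy-6-(triisopropylsilyloxymethyl)-2,3-dihydro-1-benzofuran-3-carboxylic acid as its two C3 epimers, via ketene 12 (not isolated)
Conditions: hν (365 nm), 1,4-dioxane/H2O, degassed, 15 °C
Reagents that add atoms: water, O
Why: Excitation of the diazo ketone, which the ring holds s-cis, expels N2 with a concerted 1,2-shift of the ring A carbon (C4a of the chromanone) from the carbonyl carbon to C3; this forms the bond C3–C3a of the benzofuran and makes the former C4 the ketene carbon of 12, which water converts to the acid. The closest known reaction type is the photochemical Wolff ring contraction of cyclic 2-diazo ketones, as on 2-diazo-1-tetralone, diazonaphthoquinones and 3-diazochroman-4-ones. The five-membered ring is closed by the migrating bond itself, a ring contraction by 1,2-shift and not an exo or endo cyclisation. C2 takes no part and keeps its configuration; its descriptor returns to S because C3 no longer carries nitrogen. The new stereocentre C3 is set when the enol form of the acid is protonated: the C2 aryl group, pushed pseudo-axial by allylic strain with the exocyclic C(OH)2 unit, shields one face, so the proton should enter anti to it and give mainly the cis (3R) acid, with the trans (3S) acid as the more stable epimer. This needs no control, because step 8 makes C3 planar. What the step does need is aryl migration in preference to a 1,2-hydride shift from C2 (which would give the flavone) or O–H insertion into water. The s-cis geometry, direct irradiation at a wavelength where only the diazo ketone absorbs, and the good migrating ability of the electron-rich aryl carbon are what secure it.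

Step 8
Reactants: 13 (2S)-2-(2,4-dimethoxyphenyl)-4-methoxy-6-(triisopropylsilyloxymethyl)-2,3-dihydro-1-benzofuran-3-carboxylic acid (both C3 epimers); 14 1-bromo-3,5-dimethoxybenzene
Product: 15 {[(2S,3S)-2-(2,4-dimethoxyphenyl)-3-(3,5-dimethoxyphenyl)-4-methoxy-2,3-dihydro-1-benzofuran-6-yl]methoxy}tri(propan-2-yl)silane
Conditions: NiCl2(MeOCH2CH2OMe) (10 mol %), 4,4'-di-tert-butyl-2,2'-bipyridine, [Ir(dF(CF3)ppy)2(dtbbpy)]PF6 (1–2 mol %), Cs2CO3, DMF, blue LEDs, rt
Reagents that add atoms: none
Why: Metallaphotoredox decarboxylative arylation: the excited trivalent iridium complex oxidises the carboxylate, loss of CO2 gives the planar benzylic C3 radical from either epimer of 13, and the aryl nickel bromide formed from 14 and zerovalent nickel captures it. Reductive elimination from trivalent nickel makes the C3–aryl bond on the face remote from the C2 aryl group, so the trans (2S,3S) product is expected.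

Step 9
Reactants: 15 {[(2S,3S)-2-(2,4-dimethoxyphenyl)-3-(3,5-dimethoxyphenyl)-4-methoxy-2,3-dihydro-1-benzofuran-6-yl]methoxy}tri(propan-2-yl)silane
Product: 16 [(2S,3S)-2-(2,4-dimethoxyphenyl)-3-(3,5-dimethoxyphenyl)-4-methoxy-2,3-dihydro-1-benzofuran-6-yl]methanol
Conditions: n-Bu4NF, THF, 0 °C to rt
Reagents that add atoms: none
Why: Fluoride cleavage of the silyl ether. Nothing else in 15 reacts with fluoride, and C3–H is far too weakly acidic to epimerise.

Step 10
Reactants: 16 [(2S,3S)-2-(2,4-dimethoxyphenyl)-3-(3,5-dimethoxyphenyl)-4-methoxy-2,3-dihydro-1-benzofuran-6-yl]methanol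
Product: 17 (2S,3S)-2-(2,4-dimethoxyphenyl)-3-(3,5-dimethoxyphenyl)-4-methoxy-2,3-dihydro-1-benzofuran-6-carbaldehyde
Conditions: activated MnO2, CH2Cl2, rt
Reagents that add atoms: none
Why: Selective oxidation of a benzylic alcohol to the aldehyde on activated MnO2. It stops at the aldehyde and leaves the ethers and the C2–H and C3–H bonds alone.

Step 11
Reactants: 17 (2S,3S)-2-(2,4-dimethoxyphenyl)-3-(3,5-dimethoxyphenyl)-4-methoxy-2,3-dihydro-1-benzofuran-6-carbaldehyde; 18 diethyl (4-methoxybenzyl)phosphonate
Product: 19 (2S,3S)-2-(2,4-dimethoxyphenyl)-3-(3,5-dimethoxyphenyl)-4-methoxy-6-[(E)-2-(4-methoxyphenyl)ethenyl]-2,3-dihydro-1-benzofuran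
Conditions: KOt-Bu, THF, 0 °C to rt
Reagents that add atoms: none
Why: Horner–Wadsworth–Emmons olefination; benzylic phosphonates give E-stilbenes because addition is reversible and elimination runs through the less crowded adduct. Neither stereocentre has a proton acidic enough for this base.

Step 12
Reactants: 19 (2S,3S)-2-(2,4-dimethoxyphenyl)-3-(3,5-dimethoxyphenyl)-4-methoxy-6-[(E)-2-(4-methoxyphenyl)ethenyl]-2,3-dihydro-1-benzofuran
Product: 20 4-[(2S,3S)-3-(3,5-dihydroxyphenyl)-4-hydroxy-6-[(E)-2-(4-hydroxyphenyl)ethenyl]-2,3-dihydro-1-benzofuran-2-yl]benzene-1,3-diol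
Conditions: BBr3 (excess), CH2Cl2, −78 to 0 °C; ice, aq. NaHCO3
Reagents that add atoms: none
Why: Lewis-acid cleavage of aryl methyl ethers, bromide attacking the methyl group of each boron–ether complex. Complexation of the oxygens on the C2 aryl ring lowers their donor strength and with it the tendency of C2–O1 to ionise. If the ring does open, it should close again to the same trans compound, because C3 is untouched and the two ring A oxygens are equivalent once demethylated.

## Compound list

1 | 3,5-dimethoxybenzyl alcohol | COc1cc(CO)cc(OC)c1 | starting material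
2 | [(3,5-dimethoxyphenyl)methoxy]tri(propan-2-yl)silane | COc1cc(CO[Si](C(C)C)(C(C)C)C(C)C)cc(OC)c1 | intermediate
3 | [2,6-dimethoxy-4-(triisopropylsilyloxymethyl)phenyl]lithium | [Li]c1c(OC)cc(CO[Si](C(C)C)(C(C)C)C(C)C)cc1OC | intermediate
4 | 1-[2,6-dimethoxy-4-(triisopropylsilyloxymethyl)phenyl]ethan-1-one | CC(=O)c1c(OC)cc(CO[Si](C(C)C)(C(C)C)C(C)C)cc1OC | intermediate
5 | 1-[2-hydroxy-6-methoxy-4-(triisopropylsilyloxymethyl)phenyl]ethan-1-one | CC(=O)c1c(O)cc(CO[Si](C(C)C)(C(C)C)C(C)C)cc1OC | intermediate
6 | (E)-3-(dimethylamino)-1-[2-hydroxy-6-methoxy-4-(triisopropylsilyloxymethyl)phenyl]prop-2-en-1-one | CN(C)/C=C/C(=O)c1c(O)cc(CO[Si](C(C)C)(C(C)C)C(C)C)cc1OC | intermediate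
7 | 5-methoxy-7-(triisopropylsilyloxymethyl)-4H-chromen-4-one | COc1cc(CO[Si](C(C)C)(C(C)C)C(C)C)cc2occc(=O)c12 | intermediate
8 | (2,4-dimethoxyphenyl)boronic acid | COc1ccc(B(O)O)c(OC)c1 | starting material
9 | (2S)-2-(2,4-dimethoxyphenyl)-5-methoxy-7-(triisopropylsilyloxymethyl)chroman-4-one | CC(C)[Si](C(C)C)(C(C)C)OCc1cc(OC)c2c(c1)O[C@H](c1ccc(OC)cc1OC)CC2=O | intermediate
10 | (2S)-2-(2,4-dimethoxyphenyl)-5-methoxy-3-(trifluoroacetyl)-7-(triisopropylsilyloxymethyl)chroman-4-one (C3 not defined, largely enol) | CC(C)[Si](C(C)C)(C(C)C)OCc1cc(OC)c2c(c1)O[C@H](c1ccc(OC)cc1OC)C(C(=O)C(F)(F)F)C2=O | intermediate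
11 | (2R)-3-diazo-2-(2,4-dimethoxyphenyl)-5-methoxy-7-(triisopropylsilyloxymethyl)chroman-4-one | CC(C)[Si](C(C)C)(C(C)C)OCc1cc(OC)c2c(c1)O[C@H](c1ccc(OC)cc1OC)C(=[N+]=[N-])C2=O | intermediate
12 | [(2R)-2-(2,4-dimethoxyphenyl)-4-methoxy-6-(triisopropylsilyloxymethyl)-1-benzofuran-3(2H)-ylidene]methanone (ketene) | CC(C)[Si](C(C)C)(C(C)C)OCc1cc(OC)c2c(c1)O[C@H](c1ccc(OC)cc1OC)C2=C=O | intermediate
13 | (2S)-2-(2,4-dimethoxyphenyl)-4-methoxy-6-(triisopropylsilyloxymethyl)-2,3-dihydro-1-benzofuran-3-carboxylic acid, C3 epimers (cis 2S,3R expected as the kinetic one, trans 2S,3S the more stable) | CC(C)[Si](C(C)C)(C(C)C)OCc1cc(OC)c2c(c1)O[C@H](c1ccc(OC)cc1OC)C2C(=O)O | intermediate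
14 | 1-bromo-3,5-dimethoxybenzene | COc1cc(Br)cc(OC)c1 | starting material
15 | {[(2S,3S)-2-(2,4-dimethoxyphenyl)-3-(3,5-dimethoxyphenyl)-4-methoxy-2,3-dihydro-1-benzofuran-6-yl]methoxy}tri(propan-2-yl)silane (trans) | CC(C)[Si](C(C)C)(C(C)C)OCc1cc(OC)c2c(c1)O[C@H](c1ccc(OC)cc1OC)[C@H]2c1cc(OC)cc(OC)c1 | intermediate
16 | [(2S,3S)-2-(2,4-dimethoxyphenyl)-3-(3,5-dimethoxyphenyl)-4-methoxy-2,3-dihydro-1-benzofuran-6-yl]methanol | OCc1cc(OC)c2c(c1)O[C@H](c1ccc(OC)cc1OC)[C@H]2c1cc(OC)cc(OC)c1 | intermediate
17 | (2S,3S)-2-(2,4-dimethoxyphenyl)-3-(3,5-dimethoxyphenyl)-4-methoxy-2,3-dihydro-1-benzofuran-6-carbaldehyde | O=Cc1cc(OC)c2c(c1)O[C@H](c1ccc(OC)cc1OC)[C@H]2c1cc(OC)cc(OC)c1 | intermediate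
18 | diethyl (4-methoxybenzyl)phosphonate | CCOP(=O)(Cc1ccc(OC)cc1)OCC | starting material
19 | (2S,3S)-2-(2,4-dimethoxyphenyl)-3-(3,5-dimethoxyphenyl)-4-methoxy-6-[(E)-2-(4-methoxyphenyl)ethenyl]-2,3-dihydro-1-benzofuran | COc1ccc(/C=C/c2cc(OC)c3c(c2)O[C@H](c2ccc(OC)cc2OC)[C@H]3c2cc(OC)cc(OC)c2)cc1 | intermediate
20 | 4-[(2S,3S)-3-(3,5-dihydroxyphenyl)-4-hydroxy-6-[(E)-2-(4-hydroxyphenyl)ethenyl]-2,3-dihydro-1-benzofuran-2-yl]benzene-1,3-diol | Oc1ccc(/C=C/c2cc(O)c3c(c2)O[C@H](c2ccc(O)cc2O)[C@H]3c2cc(O)cc(O)c2)cc1 | target

## Step count and least certain steps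

Total: 12 steps. Longest linear sequence: 12 steps, from 1; compounds 8, 14 and 18 are bought.

**Step 7 (key step).** Nitrogen may be lost to a free keto carbene instead of in concert with migration. A 1,2-hydride shift from C2, which O1 and the aryl group activate, would then aromatise the ring to the flavone, or the carbene would insert into water. Light-induced opening of the pyranone ring would erode C2. Fallback: from 9, without the diazo compound, an oxidative ring contraction with trivalent iodine (PhI(OAc)2, HC(OMe)3, catalytic H2SO4). In it the ring A carbon shifts from a C4 ketal to C3 as iodobenzene leaves, giving methyl (2S,3S)-2-(2,4-dimethoxyphenyl)-4-methoxy-6-(triisopropylsilyloxymethyl)-2,3-dihydro-1-benzofuran-3-carboxylate F1. LiOH in aqueous THF then returns to the route at 13. Its weak points are the acid medium and possible competing migration of the electron-rich C2 aryl group, which is why it is only the reserve.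

**Step 5.** Insertion may be slow with an ortho-substituted, electron-rich boronic acid, so that protodeboronation wins or face selectivity drops. Fallback: from 5, Claisen–Schmidt condensation with 2,4-dimethoxybenzaldehyde F2 (KOH, EtOH) gives (E)-3-(2,4-dimethoxyphenyl)-1-[2-hydroxy-6-methoxy-4-(triisopropylsilyloxymethyl)phenyl]prop-2-en-1-one F3. NaOAc in hot ethanol closes it to racemic 2-(2,4-dimethoxyphenyl)-5-methoxy-7-(triisopropylsilyloxymethyl)chroman-4-one F4. A kinetic resolution by asymmetric transfer hydrogenation ([RuCl(p-cymene)(TsDPEN)], divalent ruthenium, HCO2H/Et3N; the catalyst enantiomer that reduces the 2R ketone) turns the unwanted enantiomer into (2R,4R)-2-(2,4-dimethoxyphenyl)-5-methoxy-7-(triisopropylsilyloxymethyl)chroman-4-ol F5. The unreduced ketone is 9, where the route is rejoined.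

**Step 6.** The lithium enolate or the diketonate of 10 may reversibly open the pyranone ring by β-elimination of the phenoxide, which would lower the enantiomeric purity at C2. Fallback without a C3 carbanion: from 9, acid-catalysed nitrosation (isoamyl nitrite, catalytic HCl) gives (2R)-2-(2,4-dimethoxyphenyl)-3-(hydroxyimino)-5-methoxy-7-(triisopropylsilyloxymethyl)chroman-4-one F6. The Forster reaction with chloramine (NaOCl, aqueous NH3, 0 °C) converts the oxime to the diazo ketone, returning at 11.

**Step 8.** The electron-rich C3 radical may be oxidised to the cation, or the alkylnickel species may lose a β-hydride; both lead to aromatisation to the 2-arylbenzofuran. Simple protodecarboxylation or poor face selectivity are also possible. Fallback without photocatalyst and carbonate: from 13, N,N'-diisopropylcarbodiimide and N-hydroxyphthalimide give 1,3-dioxoisoindolin-2-yl (2S)-2-(2,4-dimethoxyphenyl)-4-methoxy-6-(triisopropylsilyloxymethyl)-2,3-dihydro-1-benzofuran-3-carboxylate F7. It is coupled with (3,5-dimethoxyphenyl)zinc chloride F8 (from 14 by magnesium insertion with LiCl, then ZnCl2) under NiCl2(MeOCH2CH2OMe) and 4,4'-di-tert-butyl-2,2'-bipyridine in THF/DMF. This returns at 15.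

**Step 12.** Heterolysis of C2–O1 is by itself reversible, but the cation may alkylate the electron-rich stilbene of a second molecule or lose the C3 proton, and acid may add to the alkene; six ethers may also not all cleave. Fallback that keeps the stilbene away from the Lewis acid and ends with fluoride:
- From 17, BBr3 in CH2Cl2 gives (2S,3S)-2-(2,4-dihydroxyphenyl)-3-(3,5-dihydroxyphenyl)-4-hydroxy-2,3-dihydro-1-benzofuran-6-carbaldehyde F9.
- t-BuMe2SiCl and imidazole give (2S,3S)-2-[2,4-bis(tert-butyldimethylsilyloxy)phenyl]-3-[3,5-bis(tert-butyldimethylsilyloxy)phenyl]-4-(tert-butyldimethylsilyloxy)-2,3-dihydro-1-benzofuran-6-carbaldehyde F10.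
- Olefination with diethyl [4-(tert-butyldimethylsilyloxy)benzyl]phosphonate F11 (NaH, THF) gives the hexasilyl ether of the target, (2S,3S)-2-[2,4-bis(tert-butyldimethylsilyloxy)phenyl]-3-[3,5-bis(tert-butyldimethylsilyloxy)phenyl]-4-(tert-butyldimethylsilyloxy)-6-{(E)-2-[4-(tert-butyldimethylsilyloxy)phenyl]ethenyl}-2,3-dihydro-1-benzofuran F12.
- n-Bu4NF buffered with AcOH in THF at 0 °C converts it to 20.

## Further compounds

F1 | step 7 | methyl (2S,3S)-2-(2,4-dimethoxyphenyl)-4-methoxy-6-(triisopropylsilyloxymethyl)-2,3-dihydro-1-benzofuran-3-carboxylate | CC(C)[Si](C(C)C)(C(C)C)OCc1cc(OC)c2c(c1)O[C@H](c1ccc(OC)cc1OC)[C@H]2C(=O)OC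
F2 | step 5 | 2,4-dimethoxybenzaldehyde | COc1ccc(C=O)c(OC)c1
F3 | step 5 | (E)-3-(2,4-dimethoxyphenyl)-1-[2-hydroxy-6-methoxy-4-(triisopropylsilyloxymethyl)phenyl]prop-2-en-1-one | COc1ccc(/C=C/C(=O)c2c(O)cc(CO[Si](C(C)C)(C(C)C)C(C)C)cc2OC)c(OC)c1
F4 | step 5 | racemic 2-(2,4-dimethoxyphenyl)-5-methoxy-7-(triisopropylsilyloxymethyl)chroman-4-one | CC(C)[Si](C(C)C)(C(C)C)OCc1cc(OC)c2c(c1)OC(c1ccc(OC)cc1OC)CC2=O
F5 | step 5 | (2R,4R)-2-(2,4-dimethoxyphenyl)-5-methoxy-7-(triisopropylsilyloxymethyl)chroman-4-ol | CC(C)[Si](C(C)C)(C(C)C)OCc1cc(OC)c2c(c1)O[C@@H](c1ccc(OC)cc1OC)C[C@H]2O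
F6 | step 6 | (2R)-2-(2,4-dimethoxyphenyl)-3-(hydroxyimino)-5-methoxy-7-(triisopropylsilyloxymethyl)chroman-4-one | CC(C)[Si](C(C)C)(C(C)C)OCc1cc(OC)c2c(c1)O[C@H](c1ccc(OC)cc1OC)C(=NO)C2=O
F7 | step 8 | 1,3-dioxoisoindolin-2-yl (2S)-2-(2,4-dimethoxyphenyl)-4-methoxy-6-(triisopropylsilyloxymethyl)-2,3-dihydro-1-benzofuran-3-carboxylate (C3 epimers) | CC(C)[Si](C(C)C)(C(C)C)OCc1cc(OC)c2c(c1)O[C@H](c1ccc(OC)cc1OC)C2C(=O)ON1C(=O)c2ccccc2C1=O
F8 | step 8 | (3,5-dimethoxyphenyl)zinc chloride | COc1cc(OC)cc([Zn]Cl)c1
F9 | step 12 | (2S,3S)-2-(2,4-dihydroxyphenyl)-3-(3,5-dihydroxyphenyl)-4-hydroxy-2,3-dihydro-1-benzofuran-6-carbaldehyde | O=Cc1cc(O)c2c(c1)O[C@H](c1ccc(O)cc1O)[C@H]2c1cc(O)cc(O)c1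
F10 | step 12 | (2S,3S)-2-[2,4-bis(tert-butyldimethylsilyloxy)phenyl]-3-[3,5-bis(tert-butyldimethylsilyloxy)phenyl]-4-(tert-butyldimethylsilyloxy)-2,3-dihydro-1-benzofuran-6-carbaldehyde | O=Cc1cc(O[Si](C)(C)C(C)(C)C)c2c(c1)O[C@H](c1ccc(O[Si](C)(C)C(C)(C)C)cc1O[Si](C)(C)C(C)(C)C)[C@H]2c1cc(O[Si](C)(C)C(C)(C)C)cc(O[Si](C)(C)C(C)(C)C)c1
F11 | step 12 | diethyl [4-(tert-butyldimethylsilyloxy)benzyl]phosphonate | CCOP(=O)(Cc1ccc(O[Si](C)(C)C(C)(C)C)cc1)OCC
F12 | step 12 | (2S,3S)-2-[2,4-bis(tert-butyldimethylsilyloxy)phenyl]-3-[3,5-bis(tert-butyldimethylsilyloxy)phenyl]-4-(tert-butyldimethylsilyloxy)-6-{(E)-2-[4-(tert-butyldimethylsilyloxy)phenyl]ethenyl}-2,3-dihydro-1-benzofuran | CC(C)(C)[Si](C)(C)Oc1ccc(/C=C/c2cc(O[Si](C)(C)C(C)(C)C)c3c(c2)O[C@H](c2ccc(O[Si](C)(C)C(C)(C)C)cc2O[Si](C)(C)C(C)(C)C)[C@H]3c2cc(O[Si](C)(C)C(C)(C)C)cc(O[Si](C)(C)C(C)(C)C)c2)cc1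
A1 | alternative 1 | methyl 5-{[(1S,2R)-1-(2,4-dimethoxyphenyl)-2-(3,5-dimethoxyphenyl)but-3-yn-1-yl]oxy}furan-3-carboxylate | COC(=O)c1coc(O[C@H](c2ccc(OC)cc2OC)[C@H](C#C)c2cc(OC)cc(OC)c2)c1
A2 | alternative 1 | methyl (2S,3S)-2-(2,4-dimethoxyphenyl)-3-(3,5-dimethoxyphenyl)-4-hydroxy-2,3-dihydrobenzofuran-6-carboxylate | COC(=O)c1cc(O)c2c(c1)O[C@H](c1ccc(OC)cc1OC)[C@H]2c1cc(OC)cc(OC)c1
A3 | alternative 2 | 5-bromo-1-[(2,4-dimethoxyphenyl)methoxy]-2-[diazo(3,5-dimethoxyphenyl)methyl]-3-methoxybenzene | COc1ccc(COc2cc(Br)cc(OC)c2C(=[N+]=[N-])c2cc(OC)cc(OC)c2)c(OC)c1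
A4 | alternative 2 | (2R,3S)-cis-6-bromo-2-(2,4-dimethoxyphenyl)-3-(3,5-dimethoxyphenyl)-4-methoxy-2,3-dihydrobenzofuran | Brc1cc(OC)c2c(c1)O[C@@H](c1ccc(OC)cc1OC)[C@H]2c1cc(OC)cc(OC)c1
A5 | alternative 3 | methyl 3-methoxy-4-(trifluoromethylsulfonyloxy)-5-(trimethylsilyl)benzoate | COC(=O)c1cc(OC)c(OS(=O)(=O)C(F)(F)F)c([Si](C)(C)C)c1
A6 | alternative 3 | (2R,3R)-2-[2,4-bis(trifluoromethylsulfonyloxy)phenyl]-3-(3,5-dimethoxyphenyl)oxirane | O1[C@H](c2ccc(OS(=O)(=O)C(F)(F)F)cc2OS(=O)(=O)C(F)(F)F)[C@H]1c1cc(OC)cc(OC)c1
A7 | alternative 3 | methyl (2S,3S)-2-[2,4-bis(trifluoromethylsulfonyloxy)phenyl]-3-(3,5-dimethoxyphenyl)-4-methoxy-2,3-dihydrobenzofuran-6-carboxylate | COC(=O)c1cc(OC)c2c(c1)O[C@H](c1ccc(OS(=O)(=O)C(F)(F)F)cc1OS(=O)(=O)C(F)(F)F)[C@H]2c1cc(OC)cc(OC)c1
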